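**Retrosynthetic overview** (eremophilane numbering: C3 ester carbinol, C4 methyl, C5 quaternary methyl, C7 isopropylidene, C8 ketone, C10 ring-fusion alkene carbon)

1. The plan rests on ring A: a C1=C2 cyclohexene in which the C3 carbinol, the C4 methyl and the quaternary C5 methyl are contiguous and mutually cis, with C10 next to C5 as the future ring-fusion sp2 carbon.
2. Last disconnections: the C7=C11 alkene (E1cB dehydration of an acetone aldol) and the C3–O ester bond (Mitsunobu esterification with inversion, using (2E,4E,6S)-6-methylocta-2,4-dienoic acid made from (S)-2-methylbutan-1-ol).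
3. Ring B (formed second): C9–C10 by aldol closure of a C8 methyl ketone onto a C10 enone; C6–C7 by Horner–Wadsworth–Emmons olefination of the C6 aldehyde and conjugate reduction.
4. Ring A (formed first): enantioselective Diels–Alder reaction of tiglic aldehyde with a (1E,3E)-1-acetoxy-4-silyloxybutadiene, forming C3–C4 and C5–C10 and fixing C4 and C5.
5. The diene comes in one step from (E,E)-1,4-diacetoxybutadiene, so that both alkene geometries are defined before the cycloaddition.

Key step: step 2

Assumption (stereochemical course): the cycloaddition is taken to follow the formyl-endo course usual for acyclic 1-oxygenated dienes (the exo preference of alpha-methyl enals belongs to cyclopentadiene). Both ring oxygens therefore emerge trans to the two methyls, and C3 is corrected by the inverting esterification in step 13.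

Assumption (sense of induction): the (R)-prolinol-derived oxazaborolidinium ion is taken to expose the C-alpha Si face of the enal, as the formyl C–H···O binding model predicts; if the sense were the reverse, the (S)-catalyst would be used.

**Route**

Step 1
Reactants: 1 (1E,3E)-buta-1,3-diene-1,4-diyl diacetate
Product: 3 (1E,3E)-4-[(tert-butyldimethylsilyl)oxy]buta-1,3-dien-1-yl acetate, via potassium (1E,3E)-4-acetoxybuta-1,3-dien-1-olate 2 (not isolated)
Conditions: KOtBu (1.0 equiv), THF, −78 to −40 °C; then TBSCl, −78 to 0 °C; distillation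
Reagents that add atoms: tert-butyldimethylsilyl chloride, CC(C)(C)[Si](C)(C)Cl
Why: Alkoxide cleavage of an enol acetate to the dienolate followed by O-silylation, both with retention of alkene geometry; only one acetate should be cleaved because loss of the second would have to expel a dianion, and the low temperature keeps the E,E dienolate from isomerising.

Step 2
Reactants: 3 (1E,3E)-4-[(tert-butyldimethylsilyl)oxy]buta-1,3-dien-1-yl acetate; 4 tiglic aldehyde, (E)-2-methylbut-2-enal
Product: 5 (1R,2S,5R,6R)-5-acetoxy-2-[(tert-butyldimethylsilyl)oxy]-1,6-dimethylcyclohex-3-ene-1-carbaldehyde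
Conditions: (R)-3,3-diphenyl-1-(o-tolyl)tetrahydro-1H,3H-pyrrolo[1,2-c][1,3,2]oxazaborole (20 mol %), Tf2NH (17 mol %), 3 (1.5 equiv), CH2Cl2, −78 to −40 °C
Reagents that add atoms: none
Why: Enantioselective Diels–Alder reaction catalysed by a protonated oxazaborolidine, whose closest precedent is the cycloaddition of alpha-substituted enals to 1-silyloxy dienes; tiglic aldehyde binds to boron through oxygen in the s-trans form with its formyl C–H against the ring oxygen, and the diene adds in a concerted but asynchronous [4+2] step in which the C3–C4 bond (acetoxy-bearing terminus to the enal beta-carbon) leads the C5–C10 bond. Ring A is closed in this intermolecular [4+2] mode, the six-membered ring being assembled from the four diene carbons (C3, C2, C1, C10) and the two enal carbons (C4, C5), with C1=C2 left as the ring alkene. C4 and C5 are set cis by suprafacial addition to the E enal and their absolute sense by the catalyst, which screens the face over its aryl group so that the diene meets the C-alpha Si/C-beta Re face; C3 and C10 are set cis to each other by the E,E geometry of the diene and are placed cis to the formyl group, trans to both methyls, by the formyl-endo arrangement. Regioselectivity is the selectivity the step needs most, and it is secured by the silyloxy group being a much stronger donor than the acetoxy group, so that the acetoxy-bearing terminus is the nucleophilic end and the developing positive charge rests on the silyloxy carbon. Addition of the dienol ether to the aldehyde carbonyl is held back by the low temperature and by the absence of free acid (the oxazaborolidine is kept in slight excess over Tf2NH). Of the four new centres only C4 and C5 must reach the target unchanged, since C10 is oxidised in step 6 and C3 is inverted in step 13, and any exo isomer is removed by chromatography.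

Step 3
Reactants: 5 (1R,2S,5R,6R)-5-acetoxy-2-[(tert-butyldimethylsilyl)oxy]-1,6-dimethylcyclohex-3-ene-1-carbaldehyde; 6 dimethyl (2-oxopropyl)phosphonate
Product: 7 (1R,4S,5R,6R)-4-[(tert-butyldimethylsilyl)oxy]-5,6-dimethyl-5-[(1E)-3-oxobut-1-en-1-yl]cyclohex-2-en-1-yl acetate
Conditions: NaH, THF, 0 °C; then 5, rt to 50 °C
Reagents that add atoms: none
Why: Horner–Wadsworth–Emmons olefination of a non-enolisable aldehyde with a stabilised ketophosphonate anion, which should give the E enone (C6=C7) and leave the acetate and the silyl ether untouched; no stereocentre is at risk because the aldehyde sits on the quaternary C5.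

Step 4
Reactants: 7 (1R,4S,5R,6R)-4-[(tert-butyldimethylsilyl)oxy]-5,6-dimethyl-5-[(1E)-3-oxobut-1-en-1-yl]cyclohex-2-en-1-yl acetate
Product: 8 (1R,4S,5R,6R)-4-[(tert-butyldimethylsilyl)oxy]-5,6-dimethyl-5-(3-oxobutyl)cyclohex-2-en-1-yl acetate
Conditions: [(Ph3P)CuH]6 (0.4 equiv), H2O (2 equiv), benzene, rt
Reagents that add atoms: none
Why: Copper hydride conjugate reduction, in which the phosphine-stabilised hydride adds 1,4 to the enone only, so the ring alkene, the allylic acetate, the silyl ether and the resulting saturated ketone are not touched.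

Step 5
Reactants: 8 (1R,4S,5R,6R)-4-[(tert-butyldimethylsilyl)oxy]-5,6-dimethyl-5-(3-oxobutyl)cyclohex-2-en-1-yl acetate
Product: 9 (1R,4S,5R,6R)-4-hydroxy-5,6-dimethyl-5-(3-oxobutyl)cyclohex-2-en-1-yl acetate
Conditions: HF (48% aq.), MeCN, 0 °C to rt
Reagents that add atoms: none
Why: Acidic fluoride desilylation, which should cleave the hindered C10 silyl ether without hydrolysing or migrating the C3 acetate; any cyclic hemiketal between the C10 hydroxyl and the C8 ketone stays in equilibrium with the open form used in step 6.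

Step 6
Reactants: 9 (1R,4S,5R,6R)-4-hydroxy-5,6-dimethyl-5-(3-oxobutyl)cyclohex-2-en-1-yl acetate
Product: 10 (1R,5R,6R)-5,6-dimethyl-4-oxo-5-(3-oxobutyl)cyclohex-2-en-1-yl acetate
Conditions: Dess–Martin periodinane, CH2Cl2, rt
Reagents that add atoms: none
Why: Dess–Martin oxidation of the allylic alcohol to the C10 enone under neutral conditions, so the gamma-acetoxy enone is never exposed to base.

Step 7
Reactants: 10 (1R,5R,6R)-5,6-dimethyl-4-oxo-5-(3-oxobutyl)cyclohex-2-en-1-yl acetate
Product: 12 (1R,2R,8aR)-1,8a-dimethyl-6-oxo-1,2,6,7,8,8a-hexahydronaphthalen-2-yl acetate, via tertiary aldol 11 (not isolated)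
Conditions: LiN(SiMe3)2 (1.05 equiv), THF, −78 °C; AcOH; then p-TsOH·H2O (cat.), benzene, 40 °C
Reagents that add atoms: none
Why: Kinetic intramolecular aldol addition followed by acid-catalysed dehydration: the hindered amide removes a methyl proton (C9) of the ketone, the enolate closes ring B on the C10 carbonyl in a 6-(enolexo)-exo-trig mode, and the tertiary allylic aldol loses water towards C9, the only neighbour carrying hydrogen, to give the linear dienone; the low temperature avoids vinylogous enolisation at C3 and Michael closure from C7.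

Step 8
Reactants: 12 (1R,2R,8aR)-1,8a-dimethyl-6-oxo-1,2,6,7,8,8a-hexahydronaphthalen-2-yl acetate
Product: 13 (4aR,5R,6R)-6-hydroxy-4a,5-dimethyl-4,4a,5,6-tetrahydronaphthalen-2(3H)-one
Conditions: K2CO3, MeOH, 0 °C
Reagents that add atoms: none
Why: Base-catalysed transesterification (methanolysis) of the acetate under mild carbonate conditions, brief and cold enough to leave the epsilon-hydroxy dienone and the C3 configuration unchanged.

Step 9
Reactants: 13 (4aR,5R,6R)-6-hydroxy-4a,5-dimethyl-4,4a,5,6-tetrahydronaphthalen-2(3H)-one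
Product: 15 (4aR,5R,6R)-6-hydroxy-3-(2-hydroxypropan-2-yl)-4a,5-dimethyl-4,4a,5,6-tetrahydronaphthalen-2(3H)-one, via dilithium alkoxide enolate 14 (not isolated)
Conditions: LiN(iPr)2 (2.2 equiv), THF, −78 °C; acetone (5 equiv), −78 °C; AcOH at −78 °C
Reagents that add atoms: acetone, CC(C)=O
Why: Directed aldol addition through a dianion: the first equivalent of base forms the C3 alkoxide, which protects that position, the second removes the alpha-prime proton at C7 kinetically to give the cross-conjugated enolate, and this adds to acetone; the new C7 centre should form mainly anti to the C5 methyl and is removed in step 14.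

Step 10
Reactants: 16 (S)-2-methylbutan-1-ol
Product: 17 (S)-2-methylbutanal
Conditions: TEMPO (1 mol %), KBr (10 mol %), NaOCl (aq., pH 9.5), CH2Cl2, 0 °C
Reagents that add atoms: none
Why: Nitroxyl-catalysed hypochlorite oxidation of a primary alcohol to the aldehyde in a buffered two-phase system at 0 °C, conditions expected to preserve the alpha stereocentre.

Step 11
Reactants: 17 (S)-2-methylbutanal; 18 triethyl 4-phosphonocrotonate, ethyl (2E)-4-(diethoxyphosphoryl)but-2-enoate
Product: 19 ethyl (2E,4E,6S)-6-methylocta-2,4-dienoate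
Conditions: LiN(SiMe3)2, THF, −78 °C; then 17, −78 to 0 °C
Reagents that add atoms: none
Why: Vinylogous Horner–Wadsworth–Emmons olefination, in which the weakly basic stabilised phosphonate anion adds at −78 °C without enolising the alpha-branched aldehyde and should deliver the 2E,4E dienoate.

Step 12
Reactants: 19 ethyl (2E,4E,6S)-6-methylocta-2,4-dienoate
Product: 20 (2E,4E,6S)-6-methylocta-2,4-dienoic acid
Conditions: LiOH, THF/MeOH/H2O, rt; then HCl (aq.)
Reagents that add atoms: lithium hydroxide, [Li+].[OH-]
Why: Saponification of the ethyl ester; the C6 hydrogen is too weakly acidic to be removed by hydroxide, so the stereocentre and both E alkenes are retained.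

Step 13
Reactants: 15 (4aR,5R,6R)-6-hydroxy-3-(2-hydroxypropan-2-yl)-4a,5-dimethyl-4,4a,5,6-tetrahydronaphthalen-2(3H)-one; 20 (2E,4E,6S)-6-methylocta-2,4-dienoic acid
Product: 21 (1R,2S,8aR)-7-(2-hydroxypropan-2-yl)-1,8a-dimethyl-6-oxo-1,2,6,7,8,8a-hexahydronaphthalen-2-yl (2E,4E,6S)-6-methylocta-2,4-dienoate
Conditions: 20 (1.5 equiv), PPh3, DIAD, toluene, 0 °C to rt
Reagents that add atoms: none
Why: Mitsunobu esterification, in which the secondary allylic C3 alcohol is activated as its alkoxyphosphonium ion and displaced by the dienoate with inversion, turning the 3R carbinol of the endo series into the 3S ester of the target while the tertiary alcohol does not react; SN2′ attack is disfavoured because C1 is the gamma carbon of the dienone, and anti elimination is not possible because the C4 hydrogen is cis to the leaving group.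

Step 14
Reactants: 21 (1R,2S,8aR)-7-(2-hydroxypropan-2-yl)-1,8a-dimethyl-6-oxo-1,2,6,7,8,8a-hexahydronaphthalen-2-yl (2E,4E,6S)-6-methylocta-2,4-dienoate
Product: 23 (1R,2S,8aR)-1,8a-dimethyl-6-oxo-7-(propan-2-ylidene)-1,2,6,7,8,8a-hexahydronaphthalen-2-yl (2E,4E,6S)-6-methylocta-2,4-dienoate, via tertiary mesylate 22 (not isolated)
Conditions: MsCl, Et3N, CH2Cl2, 0 °C; then DBU, 0 °C to rt
Reagents that add atoms: none
Why: Mesylation of the tertiary aldol followed by E1cB elimination through the C7 enolate, which can only give the conjugated tetrasubstituted C7=C11 alkene and removes the undefined C7 centre.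

**Compound list**

1 | (1E,3E)-buta-1,3-diene-1,4-diyl diacetate | CC(=O)O/C=C/C=C/OC(C)=O | starting material
2 | potassium (1E,3E)-4-acetoxybuta-1,3-dien-1-olate | CC(=O)O/C=C/C=C/[O-].[K+] | intermediate
3 | (1E,3E)-4-[(tert-butyldimethylsilyl)oxy]buta-1,3-dien-1-yl acetate | CC(=O)O/C=C/C=C/O[Si](C)(C)C(C)(C)C | intermediate
4 | tiglic aldehyde, (E)-2-methylbut-2-enal | C/C=C(\C)C=O | starting material
5 | (1R,2S,5R,6R)-5-acetoxy-2-[(tert-butyldimethylsilyl)oxy]-1,6-dimethylcyclohex-3-ene-1-carbaldehyde (both oxygens cis to the formyl group, trans to the two cis methyls) | CC(=O)O[C@@H]1C=C[C@H](O[Si](C)(C)C(C)(C)C)[C@](C)(C=O)[C@H]1C | intermediate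
6 | dimethyl (2-oxopropyl)phosphonate | CC(=O)CP(=O)(OC)OC | starting material
7 | (1R,4S,5R,6R)-4-[(tert-butyldimethylsilyl)oxy]-5,6-dimethyl-5-[(1E)-3-oxobut-1-en-1-yl]cyclohex-2-en-1-yl acetate | CC(=O)O[C@@H]1C=C[C@H](O[Si](C)(C)C(C)(C)C)[C@](C)(/C=C/C(C)=O)[C@H]1C | intermediate
8 | (1R,4S,5R,6R)-4-[(tert-butyldimethylsilyl)oxy]-5,6-dimethyl-5-(3-oxobutyl)cyclohex-2-en-1-yl acetate | CC(=O)O[C@@H]1C=C[C@H](O[Si](C)(C)C(C)(C)C)[C@](C)(CCC(C)=O)[C@H]1C | intermediate
9 | (1R,4S,5R,6R)-4-hydroxy-5,6-dimethyl-5-(3-oxobutyl)cyclohex-2-en-1-yl acetate | CC(=O)O[C@@H]1C=C[C@H](O)[C@](C)(CCC(C)=O)[C@H]1C | intermediate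
10 | (1R,5R,6R)-5,6-dimethyl-4-oxo-5-(3-oxobutyl)cyclohex-2-en-1-yl acetate | CC(=O)O[C@@H]1C=CC(=O)[C@](C)(CCC(C)=O)[C@H]1C | intermediate
11 | (1R,2R,8aR)-4a-hydroxy-1,8a-dimethyl-6-oxo-1,2,4a,5,6,7,8,8a-octahydronaphthalen-2-yl acetate (4a-epimers, both dehydrate to 12) | CC(=O)O[C@@H]1C=CC2(O)CC(=O)CC[C@]2(C)[C@H]1C | intermediate
12 | (1R,2R,8aR)-1,8a-dimethyl-6-oxo-1,2,6,7,8,8a-hexahydronaphthalen-2-yl acetate | CC(=O)O[C@@H]1C=CC2=CC(=O)CC[C@]2(C)[C@H]1C | intermediate
13 | (4aR,5R,6R)-6-hydroxy-4a,5-dimethyl-4,4a,5,6-tetrahydronaphthalen-2(3H)-one | O[C@@H]1C=CC2=CC(=O)CC[C@]2(C)[C@H]1C | intermediate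
14 | dilithium salt of 13 (C3 alkoxide, C7=C8 enolate) | [Li+].[Li+].[O-][C@@H]1C=CC2=CC([O-])=CC[C@]2(C)[C@H]1C | intermediate
15 | (4aR,5R,6R)-6-hydroxy-3-(2-hydroxypropan-2-yl)-4a,5-dimethyl-4,4a,5,6-tetrahydronaphthalen-2(3H)-one (C3 epimers of the naphthalenone, both converge in step 14) | O[C@@H]1C=CC2=CC(=O)C(C(C)(C)O)C[C@]2(C)[C@H]1C | intermediate
16 | (S)-2-methylbutan-1-ol | CC[C@H](C)CO | starting material
17 | (S)-2-methylbutanal | CC[C@H](C)C=O | intermediate
18 | triethyl 4-phosphonocrotonate, ethyl (2E)-4-(diethoxyphosphoryl)but-2-enoate | CCOC(=O)/C=C/CP(=O)(OCC)OCC | starting material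
19 | ethyl (2E,4E,6S)-6-methylocta-2,4-dienoate | CC[C@H](C)/C=C/C=C/C(=O)OCC | intermediate
20 | (2E,4E,6S)-6-methylocta-2,4-dienoic acid | CC[C@H](C)/C=C/C=C/C(=O)O | intermediate
21 | (1R,2S,8aR)-7-(2-hydroxypropan-2-yl)-1,8a-dimethyl-6-oxo-1,2,6,7,8,8a-hexahydronaphthalen-2-yl (2E,4E,6S)-6-methylocta-2,4-dienoate (C7 epimers) | CC[C@H](C)/C=C/C=C/C(=O)O[C@H]1C=CC2=CC(=O)C(C(C)(C)O)C[C@]2(C)[C@H]1C | intermediate
22 | (1R,2S,8aR)-7-[2-(methanesulfonyloxy)propan-2-yl]-1,8a-dimethyl-6-oxo-1,2,6,7,8,8a-hexahydronaphthalen-2-yl (2E,4E,6S)-6-methylocta-2,4-dienoate | CC[C@H](C)/C=C/C=C/C(=O)O[C@H]1C=CC2=CC(=O)C(C(C)(C)OS(C)(=O)=O)C[C@]2(C)[C@H]1C | intermediate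
23 | (1R,2S,8aR)-1,8a-dimethyl-6-oxo-7-(propan-2-ylidene)-1,2,6,7,8,8a-hexahydronaphthalen-2-yl (2E,4E,6S)-6-methylocta-2,4-dienoate (CNP0215744.1) | CC[C@H](C)/C=C/C=C/C(=O)O[C@H]1C=CC2=CC(=O)C(=C(C)C)C[C@]2(C)[C@H]1C | target

**Step count**

Total: 14 steps. Longest linear sequence: 11 steps (steps 1–9, 13, 14 from compound 1); the acid 20 is made in 3 steps (10–12) and joins at step 13.

**Steps most likely to fail**

Step 2 (key cycloaddition). The catalysed reaction may show poor facial or endo/exo control with this untested diene–enal pair, the dienol ether may be lost to protodesilylation, or it may add to the aldehyde carbonyl instead of the alkene. The fallback sets out from 3 and 4 and returns at 5, replacing asymmetric catalysis by a racemic cycloaddition and an enzymatic resolution. Compounds 3 and 4 would be combined without a chiral catalyst (toluene, 100–110 °C with a radical inhibitor, or 10–12 kbar in CH2Cl2 at rt), which should give the racemic endo adduct, that is 5 together with its mirror image (1S,2R,5S,6S)-5-acetoxy-2-[(tert-butyldimethylsilyl)oxy]-1,6-dimethylcyclohex-3-ene-1-carbaldehyde F1. A lipase-catalysed hydrolysis of the allylic acetate (pH 7 buffer/MTBE, enzyme picked from a screen so that F1 is the fast-reacting enantiomer) would convert F1 into (1S,2R,5S,6S)-2-[(tert-butyldimethylsilyl)oxy]-5-hydroxy-1,6-dimethylcyclohex-3-ene-1-carbaldehyde F2. Unreacted 5 is separated by chromatography and rejoins the route at 5.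

Step 13 (inverting esterification). Backside attack at C3 is hindered by the cis C4 methyl and the angular C5 methyl, so displacement may be slow and give way to acyl transfer with retention or to decomposition of the activated alcohol. The fallback sets out from 15 and returns at 23, separating activation from displacement. Compound 15 with Ms2O and Et3N (excess, CH2Cl2, 0 °C to rt) would give the bis-mesylate (1R,2R,8aR)-7-[2-(methanesulfonyloxy)propan-2-yl]-1,8a-dimethyl-6-oxo-1,2,6,7,8,8a-hexahydronaphthalen-2-yl methanesulfonate F3. Its tertiary mesylate is lost in the same flask by E1cB elimination to give (1R,2R,8aR)-1,8a-dimethyl-6-oxo-7-(propan-2-ylidene)-1,2,6,7,8,8a-hexahydronaphthalen-2-yl methanesulfonate F4. Displacement of F4 with the caesium salt of 20 (Cs2CO3, 18-crown-6, toluene or DMF, 40–60 °C) should invert C3 and give 23 directly.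

Step 9 (acetone aldol through the dianion). The enolate may be quenched by proton transfer from acetone, the tertiary aldolate may revert by retro-aldol cleavage, or the dianion may aggregate and react sluggishly. The fallback sets out from 13 and returns at 15, replacing the lithium enolate by a silyl dienol ether. Compound 13 with TESOTf (2.5 equiv) and Et3N (CH2Cl2, −78 to 0 °C) would give (4aR,5R,6R)-4a,5-dimethyl-2,6-bis[(triethylsilyl)oxy]-4,4a,5,6-tetrahydronaphthalene F5, which carries a C3 silyl ether and the cross-conjugated C7=C8 silyl enol ether. A Mukaiyama aldol addition to acetone (TiCl4, CH2Cl2, −78 °C) would give (4aR,5R,6R)-3-(2-hydroxypropan-2-yl)-4a,5-dimethyl-6-[(triethylsilyl)oxy]-4,4a,5,6-tetrahydronaphthalen-2(3H)-one F6. Aqueous HF in MeCN then removes the silyl ether to give 15.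

**Further compounds**

F1 | step 2 | (1S,2R,5S,6S)-5-acetoxy-2-[(tert-butyldimethylsilyl)oxy]-1,6-dimethylcyclohex-3-ene-1-carbaldehyde | CC(=O)O[C@H]1C=C[C@@H](O[Si](C)(C)C(C)(C)C)[C@@](C)(C=O)[C@@H]1C
F2 | step 2 | (1S,2R,5S,6S)-2-[(tert-butyldimethylsilyl)oxy]-5-hydroxy-1,6-dimethylcyclohex-3-ene-1-carbaldehyde | O[C@H]1C=C[C@@H](O[Si](C)(C)C(C)(C)C)[C@@](C)(C=O)[C@@H]1C
F3 | step 13 | (1R,2R,8aR)-7-[2-(methanesulfonyloxy)propan-2-yl]-1,8a-dimethyl-6-oxo-1,2,6,7,8,8a-hexahydronaphthalen-2-yl methanesulfonate | CS(=O)(=O)O[C@@H]1C=CC2=CC(=O)C(C(C)(C)OS(C)(=O)=O)C[C@]2(C)[C@H]1C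
F4 | step 13 | (1R,2R,8aR)-1,8a-dimethyl-6-oxo-7-(propan-2-ylidene)-1,2,6,7,8,8a-hexahydronaphthalen-2-yl methanesulfonate | CS(=O)(=O)O[C@@H]1C=CC2=CC(=O)C(=C(C)C)C[C@]2(C)[C@H]1C
F5 | step 9 | (4aR,5R,6R)-4a,5-dimethyl-2,6-bis[(triethylsilyl)oxy]-4,4a,5,6-tetrahydronaphthalene | CC[Si](CC)(CC)O[C@@H]1C=CC2=CC(O[Si](CC)(CC)CC)=CC[C@]2(C)[C@H]1C
F6 | step 9 | (4aR,5R,6R)-3-(2-hydroxypropan-2-yl)-4a,5-dimethyl-6-[(triethylsilyl)oxy]-4,4a,5,6-tetrahydronaphthalen-2(3H)-one | CC[Si](CC)(CC)O[C@@H]1C=CC2=CC(=O)C(C(C)(C)O)C[C@]2(C)[C@H]1C
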